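**Plan**
- Retrosynthesis: the 5-OH and the ring B hydroquinone are unmasked last (from 5-OMe and two benzyl ethers). The 3-OMe is cut back to 3-OH, and the C3–O bond to an enol silane oxidation. Then C4–C4a (ring C), O1–C2 and C2–C3 are cut, in that order.
- Forward: a ring B aldehyde takes up an ethynyl Grignard reagent (C2–C3), 3,4,5-trimethoxyphenol is joined at O1–C2, the alkyne terminus is oxidised to a siloxyalkyne, and ring C closes through C4–C4a. Rings A and B are bought; ring C is the only ring made.
- Enabling feature: C4–C4a joins the carbonyl carbon C4 to a ring A carbon ortho to O1. Ring A enters as a 3,4,5-trimethoxyphenoxy group whose two ortho carbons (the future C4a and C8) are equivalent, and the siloxyalkyne supplies C3 and C4 with C4 already oxygenated.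
- Stereochemistry: C2 comes from a ligand-controlled copper-catalysed propargylic etherification; C3 comes from epoxidation of the C3=C4 enol silane anti to the C2 aryl group (2,3-trans).

Key step: step 6

Remark: flavanone numbering is used (O1, C2, C3, C4, C4a to C8a; ring B primed). The spatial arrangement at C2 is constant from 9 to 18; its descriptor is S in 9–14 and R in 16–18 only because C3 outranks the aryl group once it carries oxygen. The pybox enantiomer named in step 4 is assumed to give the (S)-ether; its mirror image would be used if the induction runs the other way.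

**Step 1**
Reactants: 1 2-methoxyhydroquinone
Product: 2 1,4-bis(benzyloxy)-2-methoxybenzene
Conditions: BnBr, K2CO3, DMF, 60 °C, under N2
Reagents that add atoms: benzyl bromide, BrCc1ccccc1
Why: Williamson ether synthesis, in which both phenoxides are alkylated by benzyl bromide while exclusion of air keeps the hydroquinone from oxidising to the quinone.

**Step 2**
Reactants: 2 1,4-bis(benzyloxy)-2-methoxybenzene
Product: 4 2,5-bis(benzyloxy)-4-methoxybenzaldehyde, via aryl iminium chloride 3 (not isolated)
Conditions: POCl3, DMF, 0 → 70 °C; then ice-water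
Reagents that add atoms: N,N-dimethylformamide, CN(C)C=O; water, O
Why: Vilsmeier-Haack formylation, in which the chloroiminium ion attacks the one free position that is para to the methoxy group and ortho to a benzyloxy group, as 1,2,4-trialkoxybenzenes do, and hydrolysis of iminium salt 3 releases the aldehyde with the benzyl ethers intact.

**Step 3**
Reactants: 4 2,5-bis(benzyloxy)-4-methoxybenzaldehyde; 5 ethynylmagnesium bromide
Product: 7 rac-1-[2,5-bis(benzyloxy)-4-methoxyphenyl]prop-2-yn-1-yl acetate, via magnesium alkoxide 6 (not isolated)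
Conditions: THF, 0 °C; then Ac2O, 0 °C → rt
Reagents that add atoms: acetic anhydride, CC(=O)OC(C)=O
Why: Grignard addition of the acetylide to the aldehyde forms C2–C3 and the magnesium alkoxide 6 is O-acetylated in the same flask, the new centre being left racemic on purpose because step 4 is enantioconvergent.

**Step 4**
Reactants: 7 rac-1-[2,5-bis(benzyloxy)-4-methoxyphenyl]prop-2-yn-1-yl acetate; 8 3,4,5-trimethoxyphenol
Product: 9 5-{[(1S)-1-[2,5-bis(benzyloxy)-4-methoxyphenyl]prop-2-yn-1-yl]oxy}-1,2,3-trimethoxybenzene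
Conditions: (CuOTf)2·C6H6 (5 mol% Cu), (R,R)-Ph-pybox (10 mol%), iPr2NEt, ClCH2CH2Cl, −20 → 0 °C
Reagents that add atoms: none
Why: Copper-catalysed asymmetric propargylic substitution (etherification), in which the monovalent copper acetylide of 7 loses acetate to a copper allenylidene that is planar at the former stereocentre, so both enantiomers of 7 converge, and the phenoxide of 8 adds at the gamma carbon on the face left open by the Ph-pybox ligand, which sets C2.

**Step 5**
Reactants: 9 5-{[(1S)-1-[2,5-bis(benzyloxy)-4-methoxyphenyl]prop-2-yn-1-yl]oxy}-1,2,3-trimethoxybenzene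
Product: 12 {[(3S)-3-[2,5-bis(benzyloxy)-4-methoxyphenyl]-3-(3,4,5-trimethoxyphenoxy)prop-1-yn-1-yl]oxy}tri(propan-2-yl)silane, via lithium acetylide 10 (not isolated), via lithium ynolate 11 (not isolated)
Conditions: n-BuLi (1.0 equiv), THF, −78 °C; LiOOtBu (from tBuOOH and LiN(SiMe3)2, THF, −78 °C), −78 → 0 °C; then TIPSOTf, −78 → 0 °C
Reagents that add atoms: lithium tert-butyl peroxide, [Li+].CC(C)(C)O[O-]; triisopropylsilyl trifluoromethanesulfonate, CC(C)[Si](C(C)C)(C(C)C)OS(=O)(=O)C(F)(F)F
Why: Oxidation of a lithium acetylide by the electrophilic oxygen of lithium tert-butyl peroxide gives ynolate 11, which the bulky silyl triflate traps on oxygen (O-silylation) as the siloxyalkyne, and one equivalent of base at −78 °C removes only the acetylenic proton so that C2 is not touched.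

**Step 6**
Reactants: 12 {[(3S)-3-[2,5-bis(benzyloxy)-4-methoxyphenyl]-3-(3,4,5-trimethoxyphenoxy)prop-1-yn-1-yl]oxy}tri(propan-2-yl)silane
Product: 14 (2S)-2-[2,5-bis(benzyloxy)-4-methoxyphenyl]-5,6,7-trimethoxy-4-{[tri(propan-2-yl)silyl]oxy}-2H-chromene, via silyl ketenium triflimide 13 (not isolated)
Conditions: HNTf2 (5 mol%), CH2Cl2, −78 → −40 °C; then Et3N
Reagents that add atoms: none
Why: HNTf2 protonates the siloxyalkyne at its nucleophilic carbon C3 to give silyl ketenium ion 13, whose sp carbon C4 is attacked by the ring A carbon ortho to O1 (itself ortho to one methoxy group and para to another), and loss of the arenium proton returns the acid and leaves the enol silane. The closest known reaction type is the Brønsted acid-promoted carbocyclisation of 1-siloxy-1-alkynes onto tethered arenes, a Friedel-Crafts-type hydroarylation related to the gold- and platinum-catalysed cyclisation of aryl propargyl ethers to 2H-chromenes. Ring C closes in the 6-endo-dig mode with both alkyne carbons inside the new ring, and C4 arrives at the ketone oxidation level without passing through an acylium ion that could lose CO. No stereocentre is created, and C2 is carried through unchanged because the C2–O1 bond is not broken. Regiochemistry on ring A does not arise because the two carbons ortho to the ether oxygen are equivalent, and ring B does not compete because its free ortho carbon is far less activated and could only close a strained five-membered ring. The selectivity that must be secured is protonation of the alkyne in preference to ionisation of the activated C2–O1 ether, which the high carbon basicity of the ynol ether, the catalytic amount of acid, the low temperature and the amine quench are expected to provide.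

**Step 7**
Reactants: 14 (2S)-2-[2,5-bis(benzyloxy)-4-methoxyphenyl]-5,6,7-trimethoxy-4-{[tri(propan-2-yl)silyl]oxy}-2H-chromene
Product: 16 (2R,3R)-2-[2,5-bis(benzyloxy)-4-methoxyphenyl]-3-hydroxy-5,6,7-trimethoxy-2,3-dihydro-4H-chromen-4-one, via silyloxy epoxide 15 (not isolated)
Conditions: dimethyldioxirane (acetone solution, 1.1 equiv), CH2Cl2, −78 → −20 °C; then Bu4NF, AcOH, THF, 0 °C
Reagents that add atoms: dimethyldioxirane, CC1(C)OO1
Why: Rubottom oxidation, in which dimethyldioxirane epoxidises the electron-rich enol silane on the face anti to the C2 aryl group and fluoride-triggered collapse of silyloxy epoxide 15 (or of its silyl-migrated 3-silyloxy ketone) under acetic acid buffering gives the 2,3-trans 3-hydroxy ketone, so that C3 is set by substrate control from C2.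

**Step 8**
Reactants: 16 (2R,3R)-2-[2,5-bis(benzyloxy)-4-methoxyphenyl]-3-hydroxy-5,6,7-trimethoxy-2,3-dihydro-4H-chromen-4-one
Product: 17 (2R,3R)-2-[2,5-bis(benzyloxy)-4-methoxyphenyl]-3,5,6,7-tetramethoxy-2,3-dihydro-4H-chromen-4-one
Conditions: Me3OBF4, 1,8-bis(dimethylamino)naphthalene, 4 Å molecular sieves, CH2Cl2, 0 °C → rt
Reagents that add atoms: trimethyloxonium tetrafluoroborate, C[O+](C)C.F[B-](F)(F)F
Why: O-Methylation of the secondary alcohol with an oxonium salt and a hindered non-nucleophilic amine passes through neither an alkoxide nor an enolate, so epimerisation at C2 or C3 by ring opening to the chalcone and elimination to the flavone are not expected.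

**Step 9**
Reactants: 17 (2R,3R)-2-[2,5-bis(benzyloxy)-4-methoxyphenyl]-3,5,6,7-tetramethoxy-2,3-dihydro-4H-chromen-4-one
Product: 18 (2R,3R)-2-(2,5-dihydroxy-4-methoxyphenyl)-5-hydroxy-3,6,7-trimethoxy-2,3-dihydro-4H-chromen-4-one
Conditions: BCl3, pentamethylbenzene, CH2Cl2, −78 → 0 °C, under argon; then 1 M aq HCl
Reagents that add atoms: none
Why: Lewis acid ether cleavage, in which BCl3 removes both aryl benzyl ethers at low temperature with pentamethylbenzene trapping the benzyl cations and cleaves the 5-methoxy group selectively through its six-membered boron chelate with the C4 carbonyl, while the unchelated methyl ethers at C6, C7 and C4' and the aliphatic 3-methoxy group are expected to persist at or below 0 °C.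

**Compound list**
1 | 2-methoxyhydroquinone (2-methoxybenzene-1,4-diol) | COc1cc(O)ccc1O | starting material
2 | 1,4-bis(benzyloxy)-2-methoxybenzene | COc1cc(OCc2ccccc2)ccc1OCc1ccccc1 | intermediate
3 | N-{[2,5-bis(benzyloxy)-4-methoxyphenyl]methylidene}-N-methylmethanaminium chloride (aryl iminium chloride) | COc1cc(OCc2ccccc2)c(C=[N+](C)C)cc1OCc1ccccc1.[Cl-] | intermediate
4 | 2,5-bis(benzyloxy)-4-methoxybenzaldehyde | COc1cc(OCc2ccccc2)c(C=O)cc1OCc1ccccc1 | intermediate
5 | ethynylmagnesium bromide | C#C[Mg]Br | starting material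
6 | bromomagnesium 1-[2,5-bis(benzyloxy)-4-methoxyphenyl]prop-2-yn-1-olate, racemic (magnesium alkoxide) | COc1cc(OCc2ccccc2)c(C(O[Mg]Br)C#C)cc1OCc1ccccc1 | intermediate
7 | rac-1-[2,5-bis(benzyloxy)-4-methoxyphenyl]prop-2-yn-1-yl acetate | COc1cc(OCc2ccccc2)c(C(OC(C)=O)C#C)cc1OCc1ccccc1 | intermediate
8 | 3,4,5-trimethoxyphenol | COc1cc(O)cc(OC)c1OC | starting material
9 | 5-{[(1S)-1-[2,5-bis(benzyloxy)-4-methoxyphenyl]prop-2-yn-1-yl]oxy}-1,2,3-trimethoxybenzene | COc1cc(OCc2ccccc2)c([C@H](C#C)Oc3cc(OC)c(OC)c(OC)c3)cc1OCc1ccccc1 | intermediate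
10 | lithium acetylide of 9 (C-lithiated at the alkyne terminus, configuration as in 9) | COc1cc(OCc2ccccc2)c([C@H](C#C[Li])Oc3cc(OC)c(OC)c(OC)c3)cc1OCc1ccccc1 | intermediate
11 | lithium (3S)-3-[2,5-bis(benzyloxy)-4-methoxyphenyl]-3-(3,4,5-trimethoxyphenoxy)prop-1-yn-1-olate (lithium ynolate) | COc1cc(OCc2ccccc2)c([C@H](C#CO[Li])Oc3cc(OC)c(OC)c(OC)c3)cc1OCc1ccccc1 | intermediate
12 | {[(3S)-3-[2,5-bis(benzyloxy)-4-methoxyphenyl]-3-(3,4,5-trimethoxyphenoxy)prop-1-yn-1-yl]oxy}tri(propan-2-yl)silane | COc1cc(OCc2ccccc2)c([C@H](C#CO[Si](C(C)C)(C(C)C)C(C)C)Oc3cc(OC)c(OC)c(OC)c3)cc1OCc1ccccc1 | intermediate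
13 | O-triisopropylsilyl ketenium bis(trifluoromethanesulfonyl)imide formed by C3 protonation of 12 (configuration at C2 as in 12) | COc1cc(OCc2ccccc2)c([C@H](C=C=[O+][Si](C(C)C)(C(C)C)C(C)C)Oc3cc(OC)c(OC)c(OC)c3)cc1OCc1ccccc1.FC(F)(F)S(=O)(=O)[N-]S(=O)(=O)C(F)(F)F | intermediate
14 | (2S)-2-[2,5-bis(benzyloxy)-4-methoxyphenyl]-5,6,7-trimethoxy-4-{[tri(propan-2-yl)silyl]oxy}-2H-chromene | COc1cc(OCc2ccccc2)c([C@H]2Oc3cc(OC)c(OC)c(OC)c3C(O[Si](C(C)C)(C(C)C)C(C)C)=C2)cc1OCc1ccccc1 | intermediate
15 | (2R,3R,4R)-2-[2,5-bis(benzyloxy)-4-methoxyphenyl]-3,4-epoxy-5,6,7-trimethoxy-4-{[tri(propan-2-yl)silyl]oxy}chromane (epoxide oxygen anti to the C2 aryl group) | COc1cc(OCc2ccccc2)c([C@H]2Oc3cc(OC)c(OC)c(OC)c3[C@]4(O[Si](C(C)C)(C(C)C)C(C)C)O[C@H]24)cc1OCc1ccccc1 | intermediate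
16 | (2R,3R)-2-[2,5-bis(benzyloxy)-4-methoxyphenyl]-3-hydroxy-5,6,7-trimethoxy-2,3-dihydro-4H-chromen-4-one | COc1cc(OCc2ccccc2)c([C@H]2Oc3cc(OC)c(OC)c(OC)c3C(=O)[C@@H]2O)cc1OCc1ccccc1 | intermediate
17 | (2R,3R)-2-[2,5-bis(benzyloxy)-4-methoxyphenyl]-3,5,6,7-tetramethoxy-2,3-dihydro-4H-chromen-4-one | COc1cc(OCc2ccccc2)c([C@H]2Oc3cc(OC)c(OC)c(OC)c3C(=O)[C@@H]2OC)cc1OCc1ccccc1 | intermediate
18 | (2R,3R)-2-(2,5-dihydroxy-4-methoxyphenyl)-5-hydroxy-3,6,7-trimethoxy-2,3-dihydro-4H-chromen-4-one | COc1cc(O)c([C@H]2Oc3cc(OC)c(OC)c(O)c3C(=O)[C@@H]2OC)cc1O | target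

**Totals**
Total step count: 9. Longest linear sequence: 9 steps (1 → 18); compounds 5 and 8 are bought.

**Steps most likely to fail**

Step 6 (key cyclisation). The C2–O1 ether is benzylic to a very electron-rich ring and propargylic, so acid-promoted ionisation may compete with carbon protonation of the alkyne and erode the configuration at C2 or expel the phenol; the ketenium ion may also be lost to adventitious water. Fallback: set out from 9 and close the same C4–C4a bond without a Brønsted acid. The terminal alkyne is cyclised with (Ph3P)AuNTf2 (monovalent gold, CH2Cl2, rt) in a 6-endo-dig hydroarylation to (2S)-2-[2,5-bis(benzyloxy)-4-methoxyphenyl]-5,6,7-trimethoxy-2H-chromene F1. Catalytic OsO4 with N-methylmorpholine N-oxide in acetone–water then dihydroxylates the C3=C4 bond anti to the C2 aryl group to give the 2,3-trans-3,4-cis diol (2R,3S,4S)-2-[2,5-bis(benzyloxy)-4-methoxyphenyl]-5,6,7-trimethoxy-3,4-dihydro-2H-chromene-3,4-diol F2. Activated MnO2 in CH2Cl2 oxidises only the benzylic C4 carbinol, and the route is rejoined at 16. This detour also by-passes step 5.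

Step 4 (asymmetric etherification). Facial discrimination at the copper allenylidene may be poor with the ortho-benzyloxy aryl group, the electron-rich phenol may be alkylated at carbon instead of oxygen, and the very labile acetate may ionise without the catalyst and give racemic ether. Fallback: set out from 7 and fix C2 by resolution and stereospecific substitution. Immobilised Candida antarctica lipase B with n-butanol in tert-butyl methyl ether should, by the usual preference of this enzyme for (R)-1-arylalkyl esters, cleave one enantiomer to (1R)-1-[2,5-bis(benzyloxy)-4-methoxyphenyl]prop-2-yn-1-ol F3 and leave (1S)-1-[2,5-bis(benzyloxy)-4-methoxyphenyl]prop-2-yn-1-yl acetate F4 behind. Mitsunobu reaction of F3 with phenol 8 (PPh3, diisopropyl azodicarboxylate, toluene, 0 °C) then forms the aryl ether with inversion, and the route is rejoined at 9.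

Step 9 (global deprotection). Boron chelation may also cleave the 6-methoxy or the 3-methoxy group, hydrolysis of the boron chelate may be incomplete, and the liberated hydroquinone may oxidise in air during work-up. Fallback: set out from 17 and separate the two deprotections. MgI2·OEt2 in toluene–ether cleaves only the methoxy group peri to the carbonyl through magnesium chelation and leaves the benzyl ethers, giving (2R,3R)-2-[2,5-bis(benzyloxy)-4-methoxyphenyl]-5-hydroxy-3,6,7-trimethoxy-2,3-dihydro-4H-chromen-4-one F5. Hydrogenolysis (H2, Pd/C, EtOAc–MeOH, rt) under neutral conditions then removes both benzyl groups, and the route is rejoined at 18.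

**Further compounds**
F1 | step 6 | (2S)-2-[2,5-bis(benzyloxy)-4-methoxyphenyl]-5,6,7-trimethoxy-2H-chromene | COc1cc(OCc2ccccc2)c([C@H]2Oc3cc(OC)c(OC)c(OC)c3C=C2)cc1OCc1ccccc1
F2 | step 6 | (2R,3S,4S)-2-[2,5-bis(benzyloxy)-4-methoxyphenyl]-5,6,7-trimethoxy-3,4-dihydro-2H-chromene-3,4-diol | COc1cc(OCc2ccccc2)c([C@H]2Oc3cc(OC)c(OC)c(OC)c3[C@H](O)[C@@H]2O)cc1OCc1ccccc1
F3 | step 4 | (1R)-1-[2,5-bis(benzyloxy)-4-methoxyphenyl]prop-2-yn-1-ol | COc1cc(OCc2ccccc2)c([C@@H](C#C)O)cc1OCc1ccccc1
F4 | step 4 | (1S)-1-[2,5-bis(benzyloxy)-4-methoxyphenyl]prop-2-yn-1-yl acetate | COc1cc(OCc2ccccc2)c([C@H](C#C)OC(C)=O)cc1OCc1ccccc1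
F5 | step 9 | (2R,3R)-2-[2,5-bis(benzyloxy)-4-methoxyphenyl]-5-hydroxy-3,6,7-trimethoxy-2,3-dihydro-4H-chromen-4-one | COc1cc(OCc2ccccc2)c([C@H]2Oc3cc(OC)c(OC)c(O)c3C(=O)[C@@H]2OC)cc1OCc1ccccc1
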